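**Plan**
1. Retrosynthesis: cut the side-chain bond C1′–C2′ (sulfone alkylation), return ring B's C2–OH and C1–CO2Me to a carvone-type enone, cut the ring-A bond C5–C6 (quaternary carbon to CHCl), then the two C8a–C bonds made by enolate alkylation.
2. Forward: ring B is bought as (R)-(−)-carvone; C8a is quaternised (MeI, then 1,3-dichloropropene); the isopropenyl group becomes a β-methyl vinyl sulfone; ring A is closed at C5–C6; ring B is adjusted (C1=O → CH–CO2Me, C2=C3 → C2–OH); the sulfone arm is prenylated and desulfonylated.
3. Enabling feature: in ring A, C6 carries Cl and H next to quaternary C5 (Me + CH2R), and the two ring-A arms sit trans on C8a/C4a of ring B. C6 can therefore be an α-chloroalkyl radical born from a 3-chloroallyl group, and C5 the β-carbon of a vinyl sulfone whose α-carbon becomes C1′.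
4. Stereochemistry: C4a is bought with carvone; C8a comes from alkylation anti to the isopropenyl group; C5 and C6 are set together in the chair-like ring closure; C1 (α-face protonation) and C2 (trans-diaxial oxymercuration) are relayed by the rigid trans-decalin.

Key step: step 5

Remark: ring positions are numbered as in the target name (C1 ester-bearing, C2 carbinol, C5 quaternary ring-A carbon, C6 CHCl, C4a/C8a ring fusion, C1′ first side-chain carbon on C5); β is the face of the C8a methyl; either geometry of 1,3-dichloropropene would serve because C6 passes through a radical, and the E isomer is used.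

**Step 1**
Reactants: 1 (R)-(−)-carvone; 2 iodomethane
Product: 4 (5R,6S)-2,6-dimethyl-5-(prop-1-en-2-yl)cyclohex-2-en-1-one (6-methylcarvone; trans epimer drawn; any cis epimer is carried along), via lithium dienolate of carvone 3 (not isolated)
Conditions: LDA, THF, −78 °C; MeI, −78 → 0 °C
Reagents that add atoms: iodomethane (2), CI
Why: Kinetic deprotonation of carvone occurs at the α′-CH2 (C6) and the cross-conjugated dienolate is C-methylated there (enolate alkylation); the new centre should form mainly trans to the isopropenyl group but is erased again in step 2.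

**Step 2**
Reactants: 4 6-methylcarvone; 5 (E)-1,3-dichloroprop-1-ene
Product: 7 (5S,6S)-6-[(E)-3-chloroprop-2-en-1-yl]-2,6-dimethyl-5-(prop-1-en-2-yl)cyclohex-2-en-1-one, via lithium dienolate of 6-methylcarvone 6 (not isolated)
Conditions: LDA, THF, −78 °C; 5, DMPU, −78 → −20 °C
Reagents that add atoms: (E)-1,3-dichloroprop-1-ene (5), ClC/C=C/Cl
Why: Re-enolisation at C6 and SN2 attack on the allylic CH2Cl terminus (enolate alkylation) create the quaternary carbon; the electrophile should enter anti to the neighbouring isopropenyl group, so the methyl ends cis and the chloroallyl arm trans to it.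

**Step 3**
Reactants: 7 chloroallyl enone; 8 sodium periodate
Product: 10 (5R,6S)-5-acetyl-6-[(E)-3-chloroprop-2-en-1-yl]-2,6-dimethylcyclohex-2-en-1-one, via vicinal diol 9 (not isolated)
Conditions: OsO4 (2 mol %), NaIO4, 2,6-lutidine, dioxane–H2O, rt
Reagents that add atoms: osmium tetroxide (catalytic carrier of the oxygen atom), O=[Os](=O)(=O)=O; sodium periodate (8), [Na+].[O-]I(=O)(=O)=O
Why: Lemieux–Johnson oxidation (dihydroxylation, then periodate glycol cleavage) should attack the electron-rich 1,1-disubstituted isopropenyl alkene much faster than the enone or the chloroalkene, as in the cleavage of carvone itself to its methyl ketone; no stereocentre is made.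

**Step 4**
Reactants: 10 methyl ketone; 11 diethyl [(phenylsulfonyl)methyl]phosphonate
Product: 12 (5R,6S)-6-[(E)-3-chloroprop-2-en-1-yl]-2,6-dimethyl-5-[(E)-1-(phenylsulfonyl)prop-1-en-2-yl]cyclohex-2-en-1-one
Conditions: NaH, THF, 0 °C → rt; E isomer separated from any Z isomer
Reagents that add atoms: diethyl [(phenylsulfonyl)methyl]phosphonate (11), CCOP(=O)(CS(=O)(=O)c1ccccc1)OCC
Why: Horner–Wadsworth–Emmons olefination of the methyl ketone with the sulfonyl-stabilised phosphonate should give the trisubstituted vinyl sulfone, E because the sulfonyl group avoids the ring; the ring carbonyl is shielded by the adjacent quaternary carbon.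

**Step 5**
Reactants: 12 chloroalkene vinyl sulfone
Product: 13 (4aR,5R,6S,8aS)-6-chloro-2,5,8a-trimethyl-5-[(phenylsulfonyl)methyl]-4a,5,6,7,8,8a-hexahydronaphthalen-1(4H)-one (trans-fused; 8a-Me / 5-Me / 6-Cl β; H-4a / CH2SO2Ph α)
Conditions: Fe(acac)3 (30 mol %), PhSiH3, EtOH–ethylene glycol, 60 °C, degassed
Reagents that add atoms: none
Why: Proposed new method: An iron hydride formed from Fe(acac)3 and PhSiH3 transfers a hydrogen atom to C7 of the chloroalkene (the carbon remote from chlorine), giving the chlorine-stabilised secondary radical at C6, which adds 6-exo-trig to C5, the β-carbon of the vinyl sulfone; the α-sulfonyl radical is then reduced by Fe(II) and protonated by ethanol. The closest known reaction type is the iron-mediated reductive (Giese-type) coupling of heteroatom-substituted donor olefins, haloalkenes among them, with Michael acceptors, used here intramolecularly with a 1-chloro-1-alkene donor, which has not been shown. Ring A closes through a chair-like 6-exo transition state whose two arms are the trans-diequatorial substituents on C8a and C4a of ring B. C6: chlorine takes the pseudo-equatorial site on the radical carbon, away from the axial hydrogens on C8 and C4a, so Cl ends β-equatorial; C5: the vinyl sulfone reacts with its C=C eclipsing the C4a–H bond (allylic-strain minimum), because the other rotamer would drive the vinyl hydrogen into the axial C8a methyl, so the C5 methyl ends axial (β) and CH2SO2Ph equatorial. The step needs hydrogen-atom transfer to the chloroalkene in preference to the two electron-poor alkenes (enone and vinyl sulfone), which is the main uncertainty, and 6-exo rather than 7-endo closure, which the polarity match with the sulfonyl-activated β-carbon should secure; the equatorial C–Cl bond formed has no antiperiplanar hydrogen or carbanion to expel it.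

**Step 6**
Reactants: 13 decalin enone; 14 trifluoromethanesulfonic anhydride
Product: 15 6-chloro-2,5,8a-trimethyl-5-[(phenylsulfonyl)methyl]-4a,5,6,7,8,8a-hexahydronaphthalen-1-yl trifluoromethanesulfonate (1,3-diene C1=C2–C3=C4; stereocentres as in 13)
Conditions: Tf2O, 2,6-di-tert-butyl-4-methylpyridine, CH2Cl2, 0 °C → rt
Reagents that add atoms: trifluoromethanesulfonic anhydride (14), O=S(=O)(OS(=O)(=O)C(F)(F)F)C(F)(F)F
Why: O-Triflation of the enone and γ-deprotonation by the hindered pyridine (dienyl triflate formation) can only give the through-conjugated diene, because C8a is quaternary and C4 is the only position with a removable proton; no stereocentre is touched.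

**Step 7**
Reactants: 15 dienyl triflate; 16 carbon monoxide; 17 methanol
Product: 18 methyl 6-chloro-2,5,8a-trimethyl-5-[(phenylsulfonyl)methyl]-4a,5,6,7,8,8a-hexahydronaphthalene-1-carboxylate (2,4-dienoate; stereocentres as in 13)
Conditions: Pd(OAc)2 (5 mol %), dppf, Et3N, CO (1 atm), MeOH–DMF, 60 °C
Reagents that add atoms: carbon monoxide (16), [C-]#[O+]; methanol (17), CO
Why: Palladium-catalysed methoxycarbonylation of the alkenyl triflate (oxidative addition, CO insertion, methanolysis) installs the ester carbon on C1; the secondary alkyl chloride and the sulfone should not react with Pd(0) under these conditions.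

**Step 8**
Reactants: 18 dienoate
Product: 20 methyl 6-chloro-2,5,8a-trimethyl-5-[(phenylsulfonyl)methyl]-1,4,4a,5,6,7,8,8a-octahydronaphthalene-1-carboxylate with H-1 α (ester β; C2=C3 alkene; other centres as in 13), via lithium ester dienolate 19 (not isolated)
Conditions: L-Selectride, THF, −78 °C; then AcOH, −78 °C
Reagents that add atoms: none
Why: With C2 fully substituted, the bulky hydride should add at the δ-carbon C4 (1,6-conjugate reduction of a 2,4-dienoate); kinetic protonation of the extended enolate at C1 from the α-face, opposite the axial C8a methyl, sets H-1 α and leaves the C2=C3 double bond.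

**Step 9**
Reactants: 20 β,γ-unsaturated ester; 21 mercury(II) acetate; 22 water
Product: 24 methyl 6-chloro-2-hydroxy-2,5,8a-trimethyl-5-[(phenylsulfonyl)methyl]decahydronaphthalene-1-carboxylate (2-OH β-axial; 2-Me α; all other centres as in the target), via C3 acetoxymercurio alcohol 23 (not isolated)
Conditions: Hg(OAc)2, THF–H2O, rt; then NaBH4, aq NaOH, 0 °C
Reagents that add atoms: water (22), O
Why: Markovnikov oxymercuration–demercuration: the mercurinium ion should form on the open α-face and water open it trans-diaxially at the tertiary carbon C2 (Fürst–Plattner rule), placing OH β-axial and the methyl α-equatorial; NaBH4 then replaces mercury on C3 by hydrogen, and the sulfone and alkyl chloride are inert.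

**Step 10**
Reactants: 24 hydroxy ester sulfone; 25 1-bromo-3-methylbut-2-ene
Product: 27 methyl 6-chloro-2-hydroxy-2,5,8a-trimethyl-5-[4-methyl-1-(phenylsulfonyl)pent-3-en-1-yl]decahydronaphthalene-1-carboxylate (mixture at the sulfonyl-bearing carbon), via dilithio derivative of the hydroxy sulfone 26 (not isolated)
Conditions: LDA (2.2 equiv), THF, −78 °C; 25, −78 → −40 °C; then H2O
Reagents that add atoms: 1-bromo-3-methylbut-2-ene (25), CC(C)=CCBr
Why: Two equivalents of LDA should give the alkoxide and the α-sulfonyl carbanion, and the carbanion, the more reactive site, is C-alkylated by the allylic bromide (sulfone alkylation); the equatorial C6–Cl bond is antiperiplanar neither to the carbanion nor to a hydrogen, so cyclopropane formation and E2 loss of HCl are disfavoured, and the new sulfone-bearing centre is removed in step 11.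

**Step 11**
Reactants: 27 prenylated sulfone
Product: 28 methyl (1R,2S,4aR,5S,6S,8aS)-6-chloro-2-hydroxy-2,5,8a-trimethyl-5-(4-methylpent-3-en-1-yl)decahydronaphthalene-1-carboxylate (CNP0331104.1)
Conditions: 6% Na(Hg), Na2HPO4, MeOH–THF, −20 °C
Reagents that add atoms: none
Why: Reductive desulfonylation with buffered sodium amalgam (as in the Julia sequence) cleaves the C–S bond by electron transfer to the aryl sulfone and leaves C–H; the secondary chloride, the trisubstituted alkene and the β-hydroxy ester should survive, and no stereocentre changes.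

**Compound list**
1 | (R)-(−)-carvone | O=C1C[C@H](C(C)=C)CC=C1C | starting material
2 | iodomethane | CI | starting material
3 | lithium dienolate of carvone | [Li]OC1=C[C@H](C(C)=C)CC=C1C | intermediate
4 | (5R,6S)-2,6-dimethyl-5-(prop-1-en-2-yl)cyclohex-2-en-1-one (6-methylcarvone, trans epimer drawn) | O=C1[C@@H](C)[C@H](C(C)=C)CC=C1C | intermediate
5 | (E)-1,3-dichloroprop-1-ene | ClC/C=C/Cl | starting material
6 | lithium dienolate of 6-methylcarvone | [Li]OC1=C(C)[C@H](C(C)=C)CC=C1C | intermediate
7 | (5S,6S)-6-[(E)-3-chloroprop-2-en-1-yl]-2,6-dimethyl-5-(prop-1-en-2-yl)cyclohex-2-en-1-one | O=C1[C@@](C)(C/C=C/Cl)[C@H](C(C)=C)CC=C1C | intermediate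
8 | sodium periodate | [Na+].[O-]I(=O)(=O)=O | starting material
9 | vicinal diol from dihydroxylation of the isopropenyl group of 7 (carbinol centre as a mixture) | O=C1[C@@](C)(C/C=C/Cl)[C@H](C(C)(O)CO)CC=C1C | intermediate
10 | (5R,6S)-5-acetyl-6-[(E)-3-chloroprop-2-en-1-yl]-2,6-dimethylcyclohex-2-en-1-one | O=C1[C@@](C)(C/C=C/Cl)[C@H](C(C)=O)CC=C1C | intermediate
11 | diethyl [(phenylsulfonyl)methyl]phosphonate | CCOP(=O)(CS(=O)(=O)c1ccccc1)OCC | starting material
12 | (5R,6S)-6-[(E)-3-chloroprop-2-en-1-yl]-2,6-dimethyl-5-[(E)-1-(phenylsulfonyl)prop-1-en-2-yl]cyclohex-2-en-1-one | O=C1[C@@](C)(C/C=C/Cl)[C@H](/C(C)=C/S(=O)(=O)c2ccccc2)CC=C1C | intermediate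
13 | (4aR,5R,6S,8aS)-6-chloro-2,5,8a-trimethyl-5-[(phenylsulfonyl)methyl]-4a,5,6,7,8,8a-hexahydronaphthalen-1(4H)-one | O=C1[C@@]2(C)CC[C@H](Cl)[C@@](C)(CS(=O)(=O)c3ccccc3)[C@@H]2CC=C1C | intermediate
14 | trifluoromethanesulfonic anhydride | O=S(=O)(OS(=O)(=O)C(F)(F)F)C(F)(F)F | starting material
15 | dienyl triflate of 13 (C1=C2–C3=C4) | FC(F)(F)S(=O)(=O)OC=1[C@@]2(C)CC[C@H](Cl)[C@@](C)(CS(=O)(=O)c3ccccc3)[C@@H]2C=CC=1C | intermediate
16 | carbon monoxide | [C-]#[O+] | starting material
17 | methanol | CO | starting material
18 | methyl 2,4-dienoate from 15 | COC(=O)C=1[C@@]2(C)CC[C@H](Cl)[C@@](C)(CS(=O)(=O)c3ccccc3)[C@@H]2C=CC=1C | intermediate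
19 | lithium ester dienolate from 1,6-hydride addition to 18 | COC(O[Li])=C1[C@@]2(C)CC[C@H](Cl)[C@@](C)(CS(=O)(=O)c3ccccc3)[C@@H]2CC=C1C | intermediate
20 | β,γ-unsaturated methyl ester, H-1 α, C2=C3 alkene | COC(=O)[C@@H]1[C@@]2(C)CC[C@H](Cl)[C@@](C)(CS(=O)(=O)c3ccccc3)[C@@H]2CC=C1C | intermediate
21 | mercury(II) acetate | CC(=O)O[Hg]OC(C)=O | starting material
22 | water | O | starting material
23 | C3α-acetoxymercurio C2β-hydroxy adduct of 20 | COC(=O)[C@@H]1[C@@]2(C)CC[C@H](Cl)[C@@](C)(CS(=O)(=O)c3ccccc3)[C@@H]2C[C@@H]([Hg]OC(C)=O)[C@]1(C)O | intermediate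
24 | methyl 6-chloro-2-hydroxy-2,5,8a-trimethyl-5-[(phenylsulfonyl)methyl]decahydronaphthalene-1-carboxylate (ring centres as in the target) | COC(=O)[C@@H]1[C@@]2(C)CC[C@H](Cl)[C@@](C)(CS(=O)(=O)c3ccccc3)[C@@H]2CC[C@]1(C)O | intermediate
25 | 1-bromo-3-methylbut-2-ene (prenyl bromide) | CC(C)=CCBr | starting material
26 | dilithio derivative of 24 (lithium alkoxide and α-sulfonyl carbanion) | COC(=O)[C@@H]1[C@@]2(C)CC[C@H](Cl)[C@@](C)(C([Li])S(=O)(=O)c3ccccc3)[C@@H]2CC[C@]1(C)O[Li] | intermediate
27 | methyl 6-chloro-2-hydroxy-2,5,8a-trimethyl-5-[4-methyl-1-(phenylsulfonyl)pent-3-en-1-yl]decahydronaphthalene-1-carboxylate | COC(=O)[C@@H]1[C@@]2(C)CC[C@H](Cl)[C@@](C)(C(CC=C(C)C)S(=O)(=O)c3ccccc3)[C@@H]2CC[C@]1(C)O | intermediate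
28 | methyl (1R,2S,4aR,5S,6S,8aS)-6-chloro-2-hydroxy-2,5,8a-trimethyl-5-(4-methylpent-3-en-1-yl)decahydronaphthalene-1-carboxylate | COC(=O)[C@@H]1[C@@]2(C)CC[C@H](Cl)[C@@](C)(CCC=C(C)C)[C@@H]2CC[C@]1(C)O | target

**Step count**
Total steps: 11. Longest linear sequence: 11 steps, from (R)-(−)-carvone (1) to 28.

**Steps most likely to fail**

1. Step 5 (Proposed new method). What may go wrong:
   - hydrogen-atom transfer to the enone or the vinyl sulfone instead of the sluggish 1,2-disubstituted chloroalkene (acceptor reduction);
   - hydrogen delivery to the chlorine-bearing carbon followed by loss of chlorine;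
   - reduction of the α-chloro radical before it cyclises;
   - incomplete facial control at C5 or C6.

   Fallback with known chemistry, from 12 back to 13: mercury(II)-assisted hydrolysis of the chloroalkene (Hg(OCOCF3)2, aqueous formic acid) would give the aldehyde analogue of 12 F1. A SmI2 ketyl–olefin cyclisation (SmI2, t-BuOH, THF, −78 °C, 6-exo onto the vinyl sulfone, with the aldehyde expected to be reduced before the hindered enone) would give the 6β-hydroxy analogue of 13 F2, hydroxyl equatorial and trans to the sulfonylmethyl arm. Deoxychlorination with retention through the chlorosulfite (SOCl2, then catalytic TiCl4) would then return to 13. This detour gives up the direct setting of the C–Cl centre and depends on substitution at a neopentyl-type carbon.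

2. Step 10. What may go wrong:
   - retro-aldol opening of the lithium β-alkoxy ester;
   - deprotonation next to the ester with loss of the C1 configuration;
   - slow alkylation of the hindered neopentyl carbanion.

   Fallback, from 24 back to 27: the tertiary alcohol would first be silylated (TMSOTf, 2,6-lutidine) to the trimethylsilyl ether of 24 F3, so that no alkoxide is formed. One equivalent of LDA and prenyl bromide would give the trimethylsilyl ether of 27 F4, and fluoride (TBAF) would return to 27.

3. Step 4. What may go wrong:
   - conjugate addition of the phosphonate anion to the ring enone;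
   - enolisation of the acetyl group with epimerisation at C5;
   - slow olefination of the hindered ketone, or poor E/Z control.

   Fallback, from 7 back to 12 without the ketone: radical iodosulfonylation of the isopropenyl group (PhSO2Na, I2, EtOAc–H2O; the electrophilic sulfonyl radical adds to the terminal CH2 of the only electron-rich alkene) would give the tertiary β-iodo sulfone F5. Dehydroiodination with Et3N through the acidic α-sulfonyl hydrogen would return to 12.

**Further compounds**
F1 | step 5 | aldehyde analogue of 12 (CH2CH2CHO in place of the chloroallyl arm) | O=C1[C@@](C)(CCC=O)[C@H](/C(C)=C/S(=O)(=O)c2ccccc2)CC=C1C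
F2 | step 5 | 6β-hydroxy analogue of 13 | O=C1[C@@]2(C)CC[C@H](O)[C@@](C)(CS(=O)(=O)c3ccccc3)[C@@H]2CC=C1C
F3 | step 10 | trimethylsilyl ether of 24 | COC(=O)[C@@H]1[C@@]2(C)CC[C@H](Cl)[C@@](C)(CS(=O)(=O)c3ccccc3)[C@@H]2CC[C@]1(C)O[Si](C)(C)C
F4 | step 10 | trimethylsilyl ether of 27 | COC(=O)[C@@H]1[C@@]2(C)CC[C@H](Cl)[C@@](C)(C(CC=C(C)C)S(=O)(=O)c3ccccc3)[C@@H]2CC[C@]1(C)O[Si](C)(C)C
F5 | step 4 | tertiary β-iodo sulfone from 7 (carbinyl iodide centre as a mixture) | O=C1[C@@](C)(C/C=C/Cl)[C@H](C(C)(I)CS(=O)(=O)c2ccccc2)CC=C1C
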